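## Structural features

Sikokianin B is a 3,3''-linked biflavanone. Each half is a chroman-4-one in which a 5,7-dihydroxylated benzene ring (ring A) is fused to a dihydropyranone (ring C) carrying a para-oxygenated phenyl ring (ring B) on C2. Unit 1 (unprimed) bears the 4-methoxyphenyl group, unit 2 (doubly primed) the 4-hydroxyphenyl group, and the two rings C are joined by the single bond C3–C3'' between the two α-keto carbon atoms. The four stereocentres C2, C3, C3'' and C2'' form an unbroken chain: unit 1 is 2,3-trans (2R,3S) and unit 2 is 2,3-cis (2''R,3''R), so the molecule has no symmetry and cannot be made by dimerising one monomer. The fragile points are the two enolisable methines C3 and C3'', base-induced retro-oxa-Michael opening of either ring C (which would scramble C2 or C2''), the kinetically held cis pair of unit 2, and five free phenols beside one methyl ether that must stay distinct. The real difficulty is the crowded C3–C3'' junction between two fully substituted carbon atoms, together with relative and absolute control over four adjacent centres, one pair trans and one pair cis. The key step exploits ring C of unit 1: O1, C8a, C4a and C4 sit on the electron-rich ring A and face the C2–C3 edge, whose C2 carries a 4-methoxyphenyl group able to support positive charge. Ring C can therefore be laid down from an ortho-quinone methide (O1=C8a–C4a=C4) and an E alkene C2=C3 that already carries unit 2, flat and free of stereocentres, as a flavone on C3. Once C4 is a ketone it lies β,γ to the flavone double bond C2''=C3'' and can guide a hydrogenation catalyst to one face, which is how the cis pair is planned.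

## Logic of the disconnections

**15 back to 14.** The five phenolic O–H bonds are traced back to O–CH2Ph bonds. Benzyl is the only protecting group in the route, so one neutral final operation releases all phenols. The forward step must leave the two aryl ketones, the methyl ether and the enolisable centres C3 and C3'' untouched.

**14 back to 13.** The C2''–H and C3''–H bonds are removed, so unit 2 becomes a flavone. Two stereocentres disappear and unit 2 turns into a planar, robust substituent that survives acid, oxidant and base in the earlier steps. The forward step must add both hydrogen atoms to one face (cis), and to the face that gives 2''R,3''R; the C4 carbonyl of unit 1 is the anchor for this.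

**13 back to 12 and 11.** The C4=O bond is removed in two stages (ketone, carbinol, methylene). This is required because the cycloaddition delivers C4 as CH2. The gain is a flavan without any enolisable centre. The forward steps need a benzylic oxidation that picks C4 (activated by O1, 5-O and 7-O) over C2–H and over the benzyl ether methylenes.

**11 back to 9 and 6 through 10.** The bonds C3–C4 and O1–C2 are cut. This removes ring C of unit 1 and both of its stereocentres at once and divides the molecule into two fragments of similar size, one achiral and one flat. The forward step must give one regiochemistry (aryl on C2), the trans pair and one enantiomer. The first two follow from the polarity and the E geometry of the alkene in 6; the third must come from a chiral acid.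

**9 back to 8 and 7.** The C4–H bond formed by hydride and two O–benzyl bonds are cut, leading to a cheap trihydroxy aldehyde. The forward demands are selective bis-benzylation that spares the hydrogen-bonded hydroxyl, and a mild reduction, because 9 ionises easily.

**6 back to 4 and 5.** The bond between C3'' and the alkene carbon is cut. A cross-coupling of a 3-iodoflavone with an E-alkenylboronic acid transfers the alkene geometry unchanged. The demand is retention of E geometry at a hindered position flanked by the C2'' aryl group and the carbonyl.

**4 back to 2 (through 3) and 1.** The C3''–I bond and three O–benzyl bonds are cut, leading to a commercial trihydroxyflavone. This replaces a multi-step flavone construction by protection and one C–H functionalisation. The demand is iodination at C3'' only, which is met by deprotonation and not by electrophilic substitution, since the latter would attack C6'' or C8''.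

## Other disconnections considered

**Alternative 1:** The cut lies inside both rings A, at C4a–C8a and C4a''–C8a'', so that the two phloroglucinol rings form last.
- **Forward step.** The bis(triketo ester) A2 would be treated with Mg(OMe)2. Each C4a carbanion would attack its own terminal ester carbonyl (Claisen condensation), and loss of methanol and enolisation would give the unprotected E,E-bichalcone A1. A double oxa-Michael closure of A1 would then have to finish the target.
- **In favour.** It imitates the polyketide origin of ring A, needs no phenol protection and builds two rings and two C–C bonds in one operation. In protecting-group economy and in freedom from redox corrections it is better than the chosen plan.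
- **Against.** A2 carries eight carbonyl groups and several enolisable methylene groups, so aldol closure to resorcylates and pyranone formation compete with the Claisen mode, and making A2 with a defined diene is a long task of its own. More seriously, A1 has no stereocentre. All four centres would arise in reversible oxa-Michael closures under thermodynamic control, which favour trans units and give racemic material.
- **Comparison.** The chosen key step forms fewer bonds (one C–C, one C–O) but fixes two stereocentres by mechanism and prepares the other two for a directed addition. Alternative 1 is equal in convergence and shorter on paper after A1, but gives no handle on any of the four centres. It trades an uncertain enantioselective cycloaddition for an uncertain polyketide folding.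

**Alternative 2:** The cut is the C2''–C3'' bond of the cis unit.
- **Forward step.** In the diazoketone A4, C3'' is the diazo carbon between C4''=O and C3 of a finished trans unit 1. Rh2(S-PTTL)4 would convert it into a dirhodium carbene that inserts into a C–H bond of the ortho O–CH2–aryl ether, closing ring C of unit 2 to give A3.
- **In favour.** Carbene insertion into benzylic ether C–H bonds is known to favour cis 2,3-disubstituted oxygen heterocycles. The kinetic cis pair, the weakest point of the chosen plan, would be formed directly and under catalyst control, and neither a flavone hydrogenation nor a C4 oxidation is needed. On these two counts the alternative is better.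
- **Against.** The carbene carbon carries a secondary alkyl group with a hydrogen atom on C3, and 1,2-hydride migration to a C3=C3'' enone is the usual fast fate of such carbenes. Closure to a six-membered ring is slower than the five-membered mode. A4 cannot be made by simple diazo transfer, because the neighbouring C3 is the more acidic position and a stereocentre that base would epimerise or open by retro-oxa-Michael reaction. The chiral catalyst must also cooperate with the existing C2 and C3 centres, and the 5''-silyl ether is an extra, differentiated protecting group.
- **Comparison.** It is equal in that unit 1 must be made trans and enantiopure in either plan, and better in how the cis pair arises. It is worse in precursor access, in the chemoselectivity of the reactive intermediate and in step count, since A4 needs its own enantioselective synthesis of unit 1, a C3 acylation and a diazo installation.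

**Alternative 3:** The cut is C3–C4, the same bond as in the chosen plan but with reversed polarity, C4 being an acyl anion equivalent.
- **Forward step.** A chiral triazolium-derived carbene adds to the ring A aldehyde of A6. The resulting acyl anion equivalent attacks C3 of the exocyclic C3=C3'' enone (intramolecular Stetter reaction), ring C of unit 1 closes, and the enolate is protonated at C3'' to give A5, which is the same compound as 14.
- **In favour.** Intramolecular Stetter closure to chroman-4-ones is a well-developed asymmetric reaction. C4 arrives as the ketone, so the two oxidation steps of the chosen route are not needed, and C3 and C3'' are created in one event. In oxidation-state economy it is better; in the ring that is closed it is equal.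
- **Against.** A6 needs C2 (an α-aryloxy benzylic centre) and C2'' to be set separately beforehand. Its Z alkylidene flavanone can drift to the E isomer or to the endocyclic 3-alkylflavone under the basic conditions that liberate the carbene, which erases C2''. The acceptor carbon C3 is flanked by the substituted C2, so the conjugate addition is hindered. The cis outcome rests on a kinetic protonation at C3'' whose face must agree with that of the C–C bond formation.
- **Comparison.** The chosen route has the more accessible and more robust precursors (a flat flavone and an achiral benzyl alcohol) and sets C2 and C3 together from alkene geometry, at the price of two oxidation steps and a demanding hydrogenation. Alternative 3 is shorter after its key step (one deprotection) but longer and more fragile before it.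

Key step: step 6

**Remarks on the chemistry (assumptions).**
- 1, 5 and 7 are taken as purchasable.
- The sense of induction of the chiral acid in step 6 cannot be predicted with confidence. The (R) catalyst is written, and its mirror image would be used if a trial showed the other sense.
- 12 is carried on as the mixture of C4 epimers, because step 8 removes that centre.
- The flavone carbonyl is a hydrogen-bond acceptor only and cannot be held by the phosphoryl oxygen of a phosphoric acid. Step 6 is therefore planned with an acid that activates the quinone methide alone.

## Route

Step 1
Reactants: 1 apigenin (5,7-dihydroxy-2-(4-hydroxyphenyl)-4H-chromen-4-one)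
Product: 2 5,7-bis(benzyloxy)-2-[4-(benzyloxy)phenyl]-4H-chromen-4-one
Conditions: BnBr (4 equiv), K2CO3, DMF, 80 °C
Reagents that add atoms: benzyl bromide, BrCc1ccccc1
Why: Williamson ether synthesis; the chelated 5-hydroxyl is the slowest phenol and needs excess halide and heat. Full benzylation removes every acidic proton before the lithiation and gives one protecting group for the whole route.

Step 2
Reactants: 2 5,7-bis(benzyloxy)-2-[4-(benzyloxy)phenyl]-4H-chromen-4-one
Product: 4 5,7-bis(benzyloxy)-2-[4-(benzyloxy)phenyl]-3-iodo-4H-chromen-4-one, via 3-lithioflavone 3 (not isolated)
Conditions: LiN(iPr)2 (1.2 equiv), THF, −78 °C; then I2, −78 °C to rt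
Reagents that add atoms: iodine, II
Why: Deprotonation and iodine quench; C3–H is the only vinylic proton next to the carbonyl and is removed by the amide base at low temperature. The anionic route avoids electrophilic iodination, which would attack C6 or C8 of the electron-rich ring A.

Step 3
Reactants: 4 5,7-bis(benzyloxy)-2-[4-(benzyloxy)phenyl]-3-iodo-4H-chromen-4-one; 5 (E)-2-(4-methoxyphenyl)vinylboronic acid
Product: 6 5,7-bis(benzyloxy)-2-[4-(benzyloxy)phenyl]-3-[(E)-2-(4-methoxyphenyl)ethenyl]-4H-chromen-4-one
Conditions: Pd(PPh3)4 (5 mol %), K2CO3, 1,4-dioxane/H2O, 85 °C
Reagents that add atoms: none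
Why: Suzuki–Miyaura coupling; oxidative addition of zerovalent palladium into the C3–I bond, transmetallation and reductive elimination proceed with retention of the E geometry of the boronic acid. It is preferred to a Heck reaction with 4-methoxystyrene because it excludes the 1,1-disubstituted regioisomer.

Step 4
Reactants: 7 2,4,6-trihydroxybenzaldehyde
Product: 8 2,4-bis(benzyloxy)-6-hydroxybenzaldehyde
Conditions: BnBr (2.1 equiv), K2CO3, DMF, 0 °C to rt
Reagents that add atoms: benzyl bromide, BrCc1ccccc1
Why: Williamson ether synthesis; after two alkylations the remaining hydroxyl is hydrogen-bonded to the aldehyde and is the least nucleophilic, so the reaction should stop at the bis-ether.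

Step 5
Reactants: 8 2,4-bis(benzyloxy)-6-hydroxybenzaldehyde
Product: 9 3,5-bis(benzyloxy)-2-(hydroxymethyl)phenol
Conditions: NaBH4, THF/MeOH, 0 °C; pH 7 buffer work-up; used at once
Reagents that add atoms: none
Why: Borohydride reduction of an aryl aldehyde. The product ionises easily, so it is made cold, worked up neutral and not stored.

Step 6
Reactants: 9 3,5-bis(benzyloxy)-2-(hydroxymethyl)phenol; 6 5,7-bis(benzyloxy)-2-[4-(benzyloxy)phenyl]-3-[(E)-2-(4-methoxyphenyl)ethenyl]-4H-chromen-4-one
Product: 11 5,7-bis(benzyloxy)-3-[(2R,3S)-5,7-bis(benzyloxy)-2-(4-methoxyphenyl)chroman-3-yl]-2-[4-(benzyloxy)phenyl]-4H-chromen-4-one (trans flavan of unit 1 carrying the unit 2 flavone at C3), via ortho-quinone methide 10 (not isolated)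
Conditions: (R)-3,3'-bis(2,4,6-triisopropylphenyl)-1,1'-binaphthyl-2,2'-diyl N-triflylphosphoramide (10 mol %), 4 Å MS, CH2Cl2, −20 °C; 9 (1.5 equiv) added over 6 h
Reagents that add atoms: none
Why: The acid protonates the benzylic hydroxyl of 9, and water leaves with help from the ortho and para oxygen atoms to give ortho-quinone methide 10, held as a hydrogen-bonded ion pair on the chiral phosphoramide anion. 10 is an oxa-diene (O1=C8a–C4a=C4) that adds across the electron-rich E alkene of 6 in an inverse-electron-demand hetero-Diels–Alder reaction; the closest known reaction type is the chiral Brønsted acid catalysed (4+2) cycloaddition of quinone methides generated in situ with styrenes to give 2-arylchromans. The addition is asynchronous: C4–C3 forms first at the alkene carbon remote from the anisyl ring, the positive charge that develops at C2 is carried by the 4-methoxyphenyl group, and O1 then closes the ring, which fixes the regiochemistry (aryl on C2, flavone on C3). Ring C of unit 1 is closed by a (4+2) cycloaddition that is suprafacial on both partners; in the stepwise limit the second bond forms by 6-exo-trig capture of the para-methoxybenzylic cation by the phenolic oxygen, and recovery of the aromaticity of ring A drives the reaction. C2 and C3 are created together, and their trans relationship is dictated by the E geometry of the alkene and supported by thermodynamics (both substituents equatorial). Their absolute configuration depends on which enantiotopic face of the alkene meets C4 and is controlled by the chiral counter-anion that surrounds the methide terminus. Because the flavone carbonyl can only accept a hydrogen bond, a strongly acidic, confined catalyst that activates the electrophile alone is used in place of a bifunctional one. Chemoselectivity is needed against Friedel–Crafts self-condensation of 10 with 9 and is secured by slow addition of 9 to 6 and the catalyst; the tetrasubstituted flavone double bond and the carbonyl-deactivated ring A of unit 2 should not compete.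

Step 7
Reactants: 11 trans flavan of unit 1 carrying the unit 2 flavone at C3
Product: 12 4-hydroxy derivative of 11 (both C4 epimers; C2 and C3 as in 11)
Conditions: DDQ (1.5 equiv), CH2Cl2/H2O (10:1), 0 °C to rt
Reagents that add atoms: water, O
Why: Benzylic C–H oxidation by hydride abstraction; C4 is activated by O1, 5-O and 7-O of ring A, and the cation is trapped by water, as known for 5,7-dialkoxyflavans. The new C4 carbinol centre is not controlled (attack anti to the C3 substituent should dominate) and is erased in step 8.

Step 8
Reactants: 12 4-hydroxy derivative of 11 (both C4 epimers)
Product: 13 5,7-bis(benzyloxy)-3-[(2R,3S)-5,7-bis(benzyloxy)-2-(4-methoxyphenyl)-4-oxochroman-3-yl]-2-[4-(benzyloxy)phenyl]-4H-chromen-4-one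
Conditions: Dess–Martin periodinane, NaHCO3, CH2Cl2, rt
Reagents that add atoms: none
Why: Dess–Martin oxidation of a secondary benzylic alcohol under buffered, neutral conditions. C3 becomes α to the ketone but stays in its thermodynamically preferred trans arrangement, and no base is present that could open ring C.

Step 9
Reactants: 13 flavanone of unit 1 carrying the unit 2 flavone at C3
Product: 14 penta-O-benzylsikokianin B, (2R,3S)-5,7-bis(benzyloxy)-3-[(2R,3R)-5,7-bis(benzyloxy)-2-[4-(benzyloxy)phenyl]-4-oxochroman-3-yl]-2-(4-methoxyphenyl)chroman-4-one
Conditions: [Ir(cod)(PCy3)(py)]PF6 (10–20 mol %), H2 (20 bar), CH2Cl2, 25 °C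
Reagents that add atoms: none
Why: Proposed new method: ketone-directed homogeneous hydrogenation of the flavone C2''=C3'' bond. The cationic iridium dihydride formed from the catalyst binds the C4 carbonyl oxygen of unit 1 together with the π bond as a five-membered chelate (O, C4, C3, C3''); allylic 1,3-strain keeps C3–H in the flavone plane beside the C2'' aryl group, so C4=O reaches one face only, and both hydrogen atoms are delivered syn to that face, which puts the aryl group on C2'' and the C3 substituent on C3'' cis and gives 2''R,3''R. The closest known reaction type is the carbonyl-directed hydrogenation of tetrasubstituted β,γ-unsaturated ketones, esters and amides with this catalyst, which has not been shown on the double bond of a 3-substituted flavone.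

Step 10
Reactants: 14 penta-O-benzylsikokianin B
Product: 15 sikokianin B
Conditions: H2 (1 atm), Pd/C (10 wt %), EtOAc/MeOH, rt
Reagents that add atoms: none
Why: Hydrogenolysis of five aryl benzyl ethers. The medium is neutral, so the enolisable centres C3 and C3'' and the rings C are not disturbed, and the methyl ether and the hydrogen-bonded aryl ketones are not cleaved under these mild conditions.

## Compound list

1 | apigenin, 5,7-dihydroxy-2-(4-hydroxyphenyl)-4H-chromen-4-one | O=C1C=C(c2ccc(O)cc2)Oc2cc(O)cc(O)c12 | starting material
2 | 5,7-bis(benzyloxy)-2-[4-(benzyloxy)phenyl]-4H-chromen-4-one | O=C1C=C(c2ccc(OCc3ccccc3)cc2)Oc2cc(OCc3ccccc3)cc(OCc3ccccc3)c12 | intermediate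
3 | 3-lithio derivative of 2 (not isolated) | [Li]C1=C(c2ccc(OCc3ccccc3)cc2)Oc2cc(OCc3ccccc3)cc(OCc3ccccc3)c2C1=O | intermediate
4 | 5,7-bis(benzyloxy)-2-[4-(benzyloxy)phenyl]-3-iodo-4H-chromen-4-one | IC1=C(c2ccc(OCc3ccccc3)cc2)Oc2cc(OCc3ccccc3)cc(OCc3ccccc3)c2C1=O | intermediate
5 | (E)-2-(4-methoxyphenyl)vinylboronic acid | COc1ccc(/C=C/B(O)O)cc1 | starting material
6 | 5,7-bis(benzyloxy)-2-[4-(benzyloxy)phenyl]-3-[(E)-2-(4-methoxyphenyl)ethenyl]-4H-chromen-4-one | COc1ccc(/C=C/C2=C(c3ccc(OCc4ccccc4)cc3)Oc3cc(OCc4ccccc4)cc(OCc4ccccc4)c3C2=O)cc1 | intermediate
7 | 2,4,6-trihydroxybenzaldehyde | O=Cc1c(O)cc(O)cc1O | starting material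
8 | 2,4-bis(benzyloxy)-6-hydroxybenzaldehyde | O=Cc1c(O)cc(OCc2ccccc2)cc1OCc1ccccc1 | intermediate
9 | 3,5-bis(benzyloxy)-2-(hydroxymethyl)phenol | OCc1c(O)cc(OCc2ccccc2)cc1OCc1ccccc1 | intermediate
10 | 3,5-bis(benzyloxy)-6-methylidenecyclohexa-2,4-dien-1-one, ortho-quinone methide (not isolated) | C=C1C(=O)C=C(OCc2ccccc2)C=C1OCc1ccccc1 | intermediate
11 | 5,7-bis(benzyloxy)-3-[(2R,3S)-5,7-bis(benzyloxy)-2-(4-methoxyphenyl)chroman-3-yl]-2-[4-(benzyloxy)phenyl]-4H-chromen-4-one | COc1ccc([C@@H]2Oc3cc(OCc4ccccc4)cc(OCc4ccccc4)c3C[C@H]2C2=C(c3ccc(OCc4ccccc4)cc3)Oc3cc(OCc4ccccc4)cc(OCc4ccccc4)c3C2=O)cc1 | intermediate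
12 | 4-hydroxy derivative of 11, both C4 epimers (C4 left undefined in the SMILES) | COc1ccc([C@@H]2Oc3cc(OCc4ccccc4)cc(OCc4ccccc4)c3C(O)[C@H]2C2=C(c3ccc(OCc4ccccc4)cc3)Oc3cc(OCc4ccccc4)cc(OCc4ccccc4)c3C2=O)cc1 | intermediate
13 | 5,7-bis(benzyloxy)-3-[(2R,3S)-5,7-bis(benzyloxy)-2-(4-methoxyphenyl)-4-oxochroman-3-yl]-2-[4-(benzyloxy)phenyl]-4H-chromen-4-one | COc1ccc([C@@H]2Oc3cc(OCc4ccccc4)cc(OCc4ccccc4)c3C(=O)[C@H]2C2=C(c3ccc(OCc4ccccc4)cc3)Oc3cc(OCc4ccccc4)cc(OCc4ccccc4)c3C2=O)cc1 | intermediate
14 | penta-O-benzylsikokianin B, (2R,3S)-5,7-bis(benzyloxy)-3-[(2R,3R)-5,7-bis(benzyloxy)-2-[4-(benzyloxy)phenyl]-4-oxochroman-3-yl]-2-(4-methoxyphenyl)chroman-4-one | COc1ccc([C@@H]2Oc3cc(OCc4ccccc4)cc(OCc4ccccc4)c3C(=O)[C@H]2[C@H]2C(=O)c3c(OCc4ccccc4)cc(OCc4ccccc4)cc3O[C@H]2c2ccc(OCc3ccccc3)cc2)cc1 | intermediate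
15 | sikokianin B, (2R,3S)-3-[(2R,3R)-5,7-dihydroxy-2-(4-hydroxyphenyl)-4-oxochroman-3-yl]-5,7-dihydroxy-2-(4-methoxyphenyl)chroman-4-one | COc1ccc([C@@H]2Oc3cc(O)cc(O)c3C(=O)[C@H]2[C@H]2C(=O)c3c(O)cc(O)cc3O[C@H]2c2ccc(O)cc2)cc1 | target

## Step count and least certain steps

Total: 10 steps in two branches (steps 1–3 and steps 4–5) that meet in step 6. Longest linear sequence: 8 steps (1, 2, 3, 6, 7, 8, 9, 10).

**Step 9 (bears the label).** Three things are most likely to go wrong.
- The catalyst may not turn over, because the tetrasubstituted, push–pull double bond of the flavone binds weakly and the iridium hydride decays to inactive clusters.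
- Hydrogen may be delivered to the other face through the minor rotamer about C3–C3''.
- The benzyl ether oxygen atoms may compete as anchors.

The fallback uses known reactions only; it sets out from 11 and returns at 14. Conjugate hydride reduction of the flavone of 11 with LiBH(s-Bu)3 in THF at −78 °C, followed by protonation of the enolate at −78 °C with 2,6-di-tert-butylphenol anti to the C2'' aryl group, should give the flavan carrying the cis flavanone F1. F1 would have to be separated from its cis diastereomer of opposite C2'',C3'' configuration, since the hydride face is under substrate control only. DDQ/H2O oxidation at C4 as in step 7 would then give the 4-hydroxy compound F2, and Dess–Martin oxidation as in step 8 would give 14.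

**Step 6 (key step).** The most likely failure is poor facial selectivity at the alkene, because the methide terminus is unsubstituted and the alkene offers no hydrogen-bond donor. Next come self-condensation of 10 with the electron-rich ring of 9, and a slow cycloaddition owing to the bulky flavone on the alkene. The fallback gives up catalytic enantiocontrol; it sets out from 9 and 6 and returns at 11. The cycloaddition is run with an achiral acid, (PhO)2P(O)OH in CH2Cl2, which should give racemic material, that is 11 together with the (2S,3R) enantiomer F3. Preparative chromatography on a chiral stationary phase then supplies 11.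

**Step 7.** The C4 cation may lose the C3 proton to give a flav-3-ene conjugated with the flavone, which would be dehydrogenated further. Hydride abstraction at C2 and oxidative loss of a benzyl group are lesser risks. The fallback sets out from 11 and returns at 12. Benzylic acetoxylation with Pb(OAc)4 in benzene/AcOH, where acetate is delivered from the metal, should give the 4-acetoxyflavan F4, and methanolysis (K2CO3, MeOH) should give 12.

**Step 5.** The product may be lost during reduction and isolation through ionisation to 10, followed by a second hydride addition (over-reduction to the methylphenol) or by oligomerisation. The fallback sets out from 8 and returns at 10. After the same borohydride reduction the crude diol is condensed at once with PhB(OH)2 (MgSO4, CH2Cl2) to the cyclic boronate F5. F5 can be purified and stored, and such benzodioxaborinines are known to release quinone methides under acid, so F5 would deliver 10 directly under the conditions of step 6.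

**Step 10.** Epimerisation at C3'' (cis to trans) on the metal surface, reductive opening of the benzylic C2–O bonds, and incomplete cleavage of the hindered 5-O-benzyl groups are the risks. The fallback sets out from 14 and returns at 15 with no new compound: Lewis acid debenzylation with BCl3 and pentamethylbenzene as cation scavenger in CH2Cl2 at −78 °C, conditions under which an aryl methyl ether remote from a carbonyl group is expected to survive.

## Further compounds

F1 | step 9 | flavan of unit 1 carrying the cis flavanone of unit 2, (2R,3R)-5,7-bis(benzyloxy)-3-[(2R,3S)-5,7-bis(benzyloxy)-2-(4-methoxyphenyl)chroman-3-yl]-2-[4-(benzyloxy)phenyl]chroman-4-one | COc1ccc([C@@H]2Oc3cc(OCc4ccccc4)cc(OCc4ccccc4)c3C[C@H]2[C@H]2C(=O)c3c(OCc4ccccc4)cc(OCc4ccccc4)cc3O[C@H]2c2ccc(OCc3ccccc3)cc2)cc1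
F2 | step 9 | 4-hydroxy derivative of F1, both C4 epimers | COc1ccc([C@@H]2Oc3cc(OCc4ccccc4)cc(OCc4ccccc4)c3C(O)[C@H]2[C@H]2C(=O)c3c(OCc4ccccc4)cc(OCc4ccccc4)cc3O[C@H]2c2ccc(OCc3ccccc3)cc2)cc1
F3 | step 6 | (2S,3R) enantiomer of 11 | COc1ccc([C@H]2Oc3cc(OCc4ccccc4)cc(OCc4ccccc4)c3C[C@@H]2C2=C(c3ccc(OCc4ccccc4)cc3)Oc3cc(OCc4ccccc4)cc(OCc4ccccc4)c3C2=O)cc1
F4 | step 7 | 4-acetoxy derivative of 11, both C4 epimers | COc1ccc([C@@H]2Oc3cc(OCc4ccccc4)cc(OCc4ccccc4)c3C(OC(C)=O)[C@H]2C2=C(c3ccc(OCc4ccccc4)cc3)Oc3cc(OCc4ccccc4)cc(OCc4ccccc4)c3C2=O)cc1
F5 | step 5 | 5,7-bis(benzyloxy)-2-phenyl-4H-benzo[d][1,3,2]dioxaborinine | c1ccc(cc1)B1OCc2c(O1)cc(OCc1ccccc1)cc2OCc1ccccc1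
F0 | step 10 | none | none
A1 | alternative 1 | unprotected E,E-bichalcone | COc1ccc(/C=C(C(=O)c2c(O)cc(O)cc2O)\C(=C/c2ccc(O)cc2)C(=O)c2c(O)cc(O)cc2O)cc1
A2 | alternative 1 | bis(3,5,7-triketo methyl ester) of the E,E-diene | COc1ccc(/C=C(C(=O)CC(=O)CC(=O)CC(=O)OC)\C(=C/c2ccc(O)cc2)C(=O)CC(=O)CC(=O)CC(=O)OC)cc1
A3 | alternative 2 | protected sikokianin B with a 5''-tert-butyldimethylsilyl ether and four benzyl ethers | COc1ccc([C@@H]2Oc3cc(OCc4ccccc4)cc(OCc4ccccc4)c3C(=O)[C@H]2[C@H]2C(=O)c3c(O[Si](C)(C)C(C)(C)C)cc(OCc4ccccc4)cc3O[C@H]2c2ccc(OCc3ccccc3)cc2)cc1
A4 | alternative 2 | C3'' diazoketone on the trans flavanone of unit 1 | COc1ccc([C@@H]2Oc3cc(OCc4ccccc4)cc(OCc4ccccc4)c3C(=O)[C@H]2C(=[N+]=[N-])C(=O)c2c(O[Si](C)(C)C(C)(C)C)cc(OCc3ccccc3)cc2OCc2ccc(OCc3ccccc3)cc2)cc1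
A5 | alternative 3 | penta-O-benzylsikokianin B (identical with 14) | COc1ccc([C@@H]2Oc3cc(OCc4ccccc4)cc(OCc4ccccc4)c3C(=O)[C@H]2[C@H]2C(=O)c3c(OCc4ccccc4)cc(OCc4ccccc4)cc3O[C@H]2c2ccc(OCc3ccccc3)cc2)cc1
A6 | alternative 3 | Z-alkylidene flavanone carrying the ring A aldehyde | COc1ccc(cc1)[C@H](Oc1cc(OCc2ccccc2)cc(OCc2ccccc2)c1C=O)/C=C1\C(=O)c2c(OCc3ccccc3)cc(OCc3ccccc3)cc2O[C@H]1c1ccc(OCc2ccccc2)cc1
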